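- Two balances hold whatever the rates: c(G) + c(Z) + c(X) + c(E) stays at the G charged, if the proposed steps L to D, G + Q to E, two D to J, G to Z and D + Z to X are all there is, and every L charged sits in L, D, X or J.

the same everywhere: G 0.175 M

| flask | L | Q | remark | time |
|---|---|---|---|---|
| south | 0.38 M | 0.075 M | run made earlier |  |
| teal | 0.25 M | 0.0750 M |  | 80 min |
| grey | 0.25 M | 0.0750 M |  | 100 min |
south run (percent of the L charged)

| time / min | D / % | X / % | J / % | L / % |
|---|---|---|---|---|
| 0.667 | 37 | 0 | 0 | 59 |
| 1.33 | 61 | 0 | 0 | 36 |
| 3.00 | 84 | 2 | 0 | 12 |
| 8.00 | 97 | 2 | 0 | 1 |

(readings scatter by 2 percentage points)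
- percentages count the L that a species holds: one J counts as two
- steps that have been proposed: L -> D; G + Q -> E; 2 D -> J; G -> Z; D + Z -> X
- which of these there is most of at the end, counted by the L in it, teal (L / D / J / X)
- which of these there is most of at the end, counted by the L in it, grey (L / D / J / X)
- final amount of the leader among these, as a percentage of the L charged, in teal
- final amount of the leader among these, as a percentage of the L charged, in grey

- You start with L. The first south reading gives a first-order constant of 0.791 min⁻¹, a half-life of 0.876 min, far shorter than 80 min, so in teal and grey D holds whatever X and J do not.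
- Next comes the G budget, the Z that G can supply if Q takes its whole charge of G: 0.100 M. On that assumption G is the limiting reagent for X, at 40.0 % of the L in teal and grey.
- Then you need the pace. Z starts from nothing, so early c(Z) grows with time, and integrating the rate of D + Z makes c(X) grow with the square of time and with c(D).
- Take the last south reading, X at 2 % or 0.00760 M, scale it to teal's L and carry it forward on that square law: the estimate for reaching the budget is 35.8 min, before either end. That reading is no larger than its scatter of 2 percentage points and the square law is an early law, so this estimate is rough.
- My own commitment is therefore D leading at about 60.0 % in both flasks, less a little J. The weak link is Q: no reading shows how much G it takes.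
- The forecast gave D at 71 % (54 % to 90 %) in teal and D at 68 % (51 % to 88 %) in grey, with “X about 20–25% by 80–100 min”. Both central figures stand higher than my figure.
- The flask gives D at 56.4 % in teal and D at 52.0 % in grey, so the forecast stands 15 points and 16 points too high.

    L → D (k = 0.0120 s⁻¹)
    G + Q → E (k = 0.00500 M⁻¹ s⁻¹)
    2 D → J (k = 2.20 × 10⁻⁵ M⁻¹ s⁻¹)
    G → Z (k = 0.00130 s⁻¹)
    D + Z → X (k = 0.00170 M⁻¹ s⁻¹)

- In grey at 0.964 min, G went to Z 3.6 times as fast as to E, and by the end, with G at 0.0102 % of its charge, Q stood at 57.6 % of its charge and E at 0.0318 M. The budget plus the Q not spent is 0.143 M, which is 57.3 % of grey's L; X in grey stood at 44.7 % at the end, above the first 40.0 %, and at 57.3 % after 1000 min. A flask like grey but charged with 1.0 M of L, with E at 0.0318 M, has 14.3 % as its budget, and after 100 min it held X at 14.3 %.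

The earlier runs and the new flask come from a simulation with made-up constants; noise was put on by code.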